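## Structural features

The target is a (2S)-flavanone: a chroman-4-one in which benzo ring A is fused to the dihydropyranone ring C, with ring B attached at C2, the only stereocentre. Ring A is a fully differentiated phloroglucinol nucleus: a 5-hydroxyl hydrogen-bonded to the C4 carbonyl, a free 7-hydroxyl, and a prenyl group on C8, lodged between O7 and the ring oxygen O1 on C8a. Ring B carries three contiguous substituents (2'-prenyl, 3'-methoxy, 4'-hydroxyl), so C2 sits next to an ortho-substituted, electron-rich aryl group. C2 has no neighbouring stereocentre, but it is benzylic, α to O1 and β to the ketone, and can racemise by retro-oxa-Michael opening of ring C under base or strong acid. Both prenyl alkenes lie ortho to phenolic oxygens and cyclise to chromans or add HX under protic or strong Lewis acids; they also rule out hydrogenation and electrophilic oxidants. The real difficulty is twofold: placing prenyl on C8 and not C6, and creating C2 with defined configuration without later exposing it to ring-opening conditions. The key step uses the fact that the oxygens on C7 and C8a flank the prenyl-bearing C8, which is the 1,3-dioxygenated, 2-alkylated pattern formed when a vinylketene combines with an ynol ether. Because O1 links C8a to C2 and the C4 carbonyl links C3 to C4a, an ynol ether on the C2 oxygen and a cyclobutenone on the C4 acyl carbon can close rings A and C in one pericyclic cascade.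

## Logic of the disconnections

27 is traced to 26 by cutting the two O–CH2 acetal bonds on O5 and O4'. O4' must be masked against organolithiums and ketenes, and O5 arrives as the oxygen substituent of the four-membered ring. Giving both the same acetal lets one mild protic step finish the synthesis and avoids Lewis-acid cleavage of a peri alkyl ether next to a prenyl group and a free 7-hydroxyl. The demand is an acid mild enough for the two prenyl groups and for C2.

26 is traced to 22 by cutting C4a–C8a, C7–C8 and C6–C7. This removes rings A and C at once and leaves an open chain whose only stereocentre is the C2 carbinol carbon, with the C8 prenyl group and both ring A oxygens already in their final positions. The demand is that the forward cascade starts below the temperature at which the benzylic ynol ether fragments, and that 22 is assembled under neutral conditions.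

22 is traced through 21 to 17 and 20 by cutting C4–C4a, the only bond between the chiral chain and the four-membered ring. The cut separates a chiral aldehyde from an achiral four-carbon unit and allows a neutral alkenyl iodide–aldehyde union. The demand is that the union and the following oxidation use neither acid (ynol ether) nor base (β-elimination of the alkynyloxy group).

20 is traced through 19 to 18 by cutting the C–I bond and the O–CH2 bond. This is simple functionalisation of a symmetric dione, and it demands only that the vinylogous ester be handled without acid.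

17 is traced through 16 to 15 by oxidation-level and protecting-group changes at C4. C4 is carried as a silyl-protected primary alcohol because no carbonyl group at C4 would survive the strong bases of ynol ether formation. The demand is a fluoride deprotection and a buffered oxidation that the ynol ether tolerates.

15 is traced to 11, 12 and 3 by cutting the alkynyl C8a–O1 bond and the C8–CH2 bond of the future 8-prenyl group. The two alkyne carbons come from 12 and the prenyl group from 3, and the carbinol C–O bond is never broken, so the configuration is kept. The demand is that everything else in 11 withstands KH and n-BuLi.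

11 is traced through 10 and 9 to 6 and 7 by cutting C2–C3. An acetate aldol addition creates the stereocentre and brings in C3 and C4 in one step, and the auxiliary is cleaved by the same reduction that sets C4 at the alcohol level. The demand is facial control on an ortho-substituted, electron-rich aldehyde without Lewis acids.

6 is traced to 2 and 3 by cutting the C2'–CH2 bond, and 2 to 1 by cutting the O–CH2 bond. The prenyl group enters at the one ring position that lies between the masked formyl group and the methoxy group. The demand is regiocontrol of the metalation against the second oxygen director on the ring.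

## Other disconnections considered

Alternative 1: Ring C is cut at C4a–C4, C4–C3 and O1–C2, giving iodophenol A1, carbon monoxide A2 and arylacetylene A3. In the forward step PdCl2(PPh3)2, reduced in situ to zerovalent palladium, inserts into the C4a–I bond, takes up A2, couples with A3, and the C8a phenol closes the ring by 6-endo addition to give flavone A4.
- In favour: three components converge in one operation, each elementary step is well precedented, and prenyl groups and MOM ethers should tolerate the conditions. On precedent and convergence this alternative is better than the chosen plan.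
- Against: A4 has no stereocentre. C2 would have to be created afterwards by enantioselective 1,4-reduction of the flavone double bond, next to an ortho-substituted ring B and without touching two prenyl alkenes or the ketone. That is the least developed transformation in the whole sequence. A1 is a hexasubstituted arene that needs its own regiocontrolled synthesis, and 5-exo closure to an aurone can compete.
- Comparison: on structure, the alternative postpones the stereochemical problem to the hardest point, whereas the chosen plan sets C2 by an aldol addition and never breaks a bond to it. On mechanism the alternative is safer. On step economy the two are similar up to A4, but the alternative then needs the reduction and three deprotections.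

Alternative 2: The two aryl–CH2 bonds of the prenyl groups (C8–CH2 and C2'–CH2) are cut, leading back to bis-ether A5. In the forward step heating with Eu(fod)3, a trivalent europium complex, moves the 5-O-prenyl group to C6 by Claisen rearrangement and on to C8 by Cope rearrangement, and moves the 3'-O-(1,1-dimethylallyl) group to C2' by Claisen rearrangement, giving A6.
- In favour: the relay to C8 is established pericyclic chemistry, and both acid-sensitive prenyl groups arrive late. On this point it is better than the chosen plan, which carries both prenyl groups through organolithium, oxidation and photochemical steps.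
- Against: the flavanone core and C2 must exist before the key step, so the enantioselective problem is not addressed by it. Warming a 5-oxygenated flavanone with a Lewis acid invites reversible opening of ring C and erosion of C2. The relay may stop at the C6 stage. The tertiary allyl aryl ether of A5 needs a two-step installation and ionises easily. A6 still requires selective 3'-O-methylation and deprotection.
- Comparison: on structure, the alternative decorates a finished core while the chosen plan builds ring A with its substituents in place. On mechanism the alternative is better precedented. On step economy the two are comparable once an asymmetric synthesis of A5 is counted.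

Alternative 3: The O1–C8a bond is cut, leading to bromo diol A7. In the forward step CuI with 3,4,7,8-tetramethyl-1,10-phenanthroline and Cs2CO3 couples the C2 hydroxyl with the aryl bromide to close ring C as flavan-4-ol A8.
- In favour: the C2 carbinol comes from the same kind of aldol chemistry as in the chosen plan and its C–O bond is not broken, so on stereocontrol the alternative is the equal of the chosen plan. Regiochemistry on ring A is fixed by the position of bromine, and the coupling type is known, so on mechanistic certainty it is better.
- Against: A7 needs a hexasubstituted bromoarene made separately. The bromide is flanked by the prenyl group and the side chain and sits on an electron-rich ring, which is a poor situation for copper insertion. C4 must be carried as an alcohol because a β-hydroxy ketone would eliminate under the base, so oxidation at C4 and three deprotections follow A8.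
- Comparison: on structure, the chosen plan creates the arene while the alternative must first assemble it. On step economy the alternative is longer.

Key step: step 13

Remark on the chemistry: 18 is taken as a commercial compound (it is also the acid hydrolysis product of 3-ethoxycyclobut-2-en-1-one), and the established sense of induction of 7 (the S reagent giving the S-configured β-hydroxy ester when the aldehyde substituent outranks the CH2CO group) is assumed to hold for 6.

Abbreviation: Ar = 3-methoxy-4-(methoxymethoxy)-2-(3-methylbut-2-en-1-yl)phenyl.

## Route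

Step 1
Reactants: 1 vanillin (4-hydroxy-3-methoxybenzaldehyde)
Product: 2 3-methoxy-4-(methoxymethoxy)benzaldehyde
Conditions: MOMCl, iPr2NEt, CH2Cl2, 0 °C → rt
Reagents that add atoms: chloromethyl methyl ether (MOMCl), COCCl
Why: Williamson-type O-alkylation of the phenol with the reactive α-chloro ether; the acetal ether is inert to the organolithium and hydride reagents used later and leaves with dilute acid at the end.

Step 2
Reactants: 2 3-methoxy-4-(methoxymethoxy)benzaldehyde; 3 prenyl bromide (1-bromo-3-methylbut-2-ene)
Product: 6 3-methoxy-4-(methoxymethoxy)-2-(3-methylbut-2-en-1-yl)benzaldehyde, via lithium α-amino alkoxide 4 (not isolated), via C2-lithiated amino alkoxide 5 (not isolated)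
Conditions: LiN(Me)CH2CH2NMe2, THF, −20 °C; n-BuLi, −20 °C; CuBr·SMe2 (cat.), 3, −78 °C → rt; H2O
Reagents that add atoms: none
Why: Directed ortho-metalation through an in situ α-amino alkoxide: the lithium amide adds to the formyl group, masking it and creating a chelating director, so n-BuLi removes the C2 proton lying between this group and the 3-methoxy group; copper-catalysed SN2 allylation installs prenyl and water regenerates the aldehyde.

Step 3
Reactants: 6 3-methoxy-4-(methoxymethoxy)-2-(3-methylbut-2-en-1-yl)benzaldehyde; 7 (S)-2-hydroxy-1,2,2-triphenylethyl acetate ((S)-HYTRA)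
Product: 9 (S)-2-hydroxy-1,2,2-triphenylethyl (3S)-3-hydroxy-3-Ar-propanoate, via dilithium enolate 8 (not isolated)
Conditions: 7, LiN(iPr)2 (2.1 equiv), THF, −78 → 0 °C; MgBr2, −78 °C; 6, −115 °C
Reagents that add atoms: none
Why: Acetate aldol addition of the doubly deprotonated chiral acetate (HYTRA aldol): the triphenylglycol-derived enolate differentiates the aldehyde faces, the (S)-reagent delivering the (S)-carbinol, and the major diastereomer can be enriched by crystallisation; no Lewis acid strong enough to harm the MOM ether or the prenyl group is present.

Step 4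
Reactants: 9 (S)-2-hydroxy-1,2,2-triphenylethyl (3S)-3-hydroxy-3-Ar-propanoate
Product: 10 (1S)-1-Ar-propane-1,3-diol
Conditions: LiAlH4, THF, 0 °C → rt
Reagents that add atoms: none
Why: Hydride reduction of the ester to the primary alcohol releases the chiral diol auxiliary and gives the 1,3-diol without touching the carbinol stereocentre.

Step 5
Reactants: 10 (1S)-1-Ar-propane-1,3-diol
Product: 11 (1S)-1-Ar-3-[(triisopropylsilyl)oxy]propan-1-ol
Conditions: TIPSCl, imidazole, CH2Cl2, 0 °C
Reagents that add atoms: chlorotriisopropylsilane (TIPSCl), CC(C)[Si](Cl)(C(C)C)C(C)C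
Why: Sterically controlled silylation of the primary hydroxyl in the presence of the hindered benzylic one; triisopropylsilyl is chosen because it resists base-induced 1,5-migration to the neighbouring alkoxide in step 6.

Step 6
Reactants: 11 (1S)-1-Ar-3-[(triisopropylsilyl)oxy]propan-1-ol; 12 trichloroethylene; 3 prenyl bromide
Product: 15 triisopropyl{(3S)-3-Ar-3-[(5-methylhex-4-en-1-yn-1-yl)oxy]propoxy}silane, via (E)-1,2-dichlorovinyl ether 13 (not isolated), via lithium alkynyl ether 14 (not isolated)
Conditions: KH, THF, 0 °C; 12, −50 °C → rt; n-BuLi (2.3 equiv), −78 °C; DMPU, 3, −78 → −20 °C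
Reagents that add atoms: none
Why: Trichloroethylene route to alkynyl ethers: the potassium alkoxide adds to dichloroacetylene formed in situ, n-BuLi effects dehydrochlorination and chlorine–lithium exchange to the acetylide, and SN2 alkylation at the primary carbon of 3 gives the internal ynol ether; the carbinol C–O bond is never broken, so the configuration is retained.

Step 7
Reactants: 15 triisopropyl{(3S)-3-Ar-3-[(5-methylhex-4-en-1-yn-1-yl)oxy]propoxy}silane
Product: 16 (3S)-3-Ar-3-[(5-methylhex-4-en-1-yn-1-yl)oxy]propan-1-ol
Conditions: Bu4NF, THF, 0 °C → rt
Reagents that add atoms: none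
Why: Fluoride-mediated desilylation under non-acidic conditions, which the acid-labile ynol ether tolerates.

Step 8
Reactants: 16 (3S)-3-Ar-3-[(5-methylhex-4-en-1-yn-1-yl)oxy]propan-1-ol
Product: 17 (3S)-3-Ar-3-[(5-methylhex-4-en-1-yn-1-yl)oxy]propanal
Conditions: Dess–Martin periodinane, pyridine, CH2Cl2, 0 °C
Reagents that add atoms: none
Why: Dess–Martin oxidation of the primary alcohol under buffered, non-aqueous conditions avoids both acid (ynol ether hydration) and strong base (β-elimination of the alkynyloxy group from the aldehyde).

Step 9
Reactants: 18 cyclobutane-1,3-dione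
Product: 19 3-(methoxymethoxy)cyclobut-2-en-1-one
Conditions: MOMCl, iPr2NEt, CH2Cl2, 0 °C
Reagents that add atoms: chloromethyl methyl ether (MOMCl), COCCl
Why: O-Alkylation of the strongly acidic enol of the 1,3-dione with a hard electrophile gives the vinylogous ester; the MOM group is chosen so that the future O5 is unmasked together with O4' in the last step.

Step 10
Reactants: 19 3-(methoxymethoxy)cyclobut-2-en-1-one
Product: 20 2-iodo-3-(methoxymethoxy)cyclobut-2-en-1-one
Conditions: N-iodosuccinimide, MeCN, 0 °C → rt, dark
Reagents that add atoms: N-iodosuccinimide, O=C1CCC(=O)N1I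
Why: Electrophilic α-iodination of a vinylogous ester: C2 is the nucleophilic β-carbon of the enol ether, and proton loss from the iodinated oxocarbenium ion restores the enone.

Step 11
Reactants: 17 (3S)-3-Ar-3-[(5-methylhex-4-en-1-yn-1-yl)oxy]propanal; 20 2-iodo-3-(methoxymethoxy)cyclobut-2-en-1-one
Product: 21 2-{(3S)-3-Ar-1-hydroxy-3-[(5-methylhex-4-en-1-yn-1-yl)oxy]propyl}-3-(methoxymethoxy)cyclobut-2-en-1-one (both epimers at the new carbinol carbon)
Conditions: CrCl2 (4 equiv), NiCl2 (2 mol%), DMF, rt
Reagents that add atoms: none
Why: Nozaki–Hiyama–Kishi coupling: zerovalent nickel inserts into the alkenyl C–I bond and transmetalation to trivalent chromium gives an alkenylchromium species that adds chemoselectively to the aldehyde under neutral conditions, sparing the ynol ether and the enolisable β-alkoxy aldehyde; the new carbinol centre is uncontrolled and is removed in step 12.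

Step 12
Reactants: 21 2-{(3S)-3-Ar-1-hydroxy-3-[(5-methylhex-4-en-1-yn-1-yl)oxy]propyl}-3-(methoxymethoxy)cyclobut-2-en-1-one
Product: 22 2-{(3S)-3-Ar-3-[(5-methylhex-4-en-1-yn-1-yl)oxy]propanoyl}-3-(methoxymethoxy)cyclobut-2-en-1-one
Conditions: Dess–Martin periodinane, pyridine, CH2Cl2, 0 °C; filtration through neutral alumina
Reagents that add atoms: none
Why: Dess–Martin oxidation of the secondary carbinol to the ketone under buffered anhydrous conditions; the electrophilic acylated vinylogous ester meets neither water nor nucleophiles and is used at once.

Step 13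
Reactants: 22 2-{(3S)-3-Ar-3-[(5-methylhex-4-en-1-yn-1-yl)oxy]propanoyl}-3-(methoxymethoxy)cyclobut-2-en-1-one
Product: 26 (2S)-2-Ar-7-hydroxy-5-(methoxymethoxy)-8-(3-methylbut-2-en-1-yl)chroman-4-one, via acyl vinylketene 23 (not isolated), via fused vinylcyclobutenone 24 (not isolated), via dienylketene 25 (not isolated)
Conditions: hν (350 nm, Pyrex), PhMe (0.005 M), 5 °C; then 80 °C, dark
Reagents that add atoms: none
Why: Proposed new method: light opens the cyclobutenone of 22 by four-electron electrocyclic cleavage of its C(=O)–CH2 bond, giving acyl vinylketene 23 without heating the ynol ether. The electron-rich β-carbon of the tethered ynol ether (future C8) attacks the ketene carbon (future C7) and the alkoxy-stabilised cationic carbon (C8a) then bonds to the ketene α-carbon (C4a); this stepwise [2+2] closes ring C as a six-membered ring fused to a new cyclobutenone, 24. On warming, 24 opens by a second four-electron electrocyclic step to dienylketene 25, the ring fusion leaving only inward rotation of the vinyl group, and six-electron electrocyclisation between C7 and C6 followed by enolisation closes ring A as the phenol 26. The closest known reaction type is the Danheiser benzannulation of cyclobutenones with alkoxy- or siloxyalkynes; new here are the tether through O1 and the acyl substituent on the vinylketene. No stereocentre is formed: the quaternary centre of 24 disappears on aromatisation, and the C2–O and C2–H bonds are spectators, so the configuration set in step 3 is carried through. Regiochemistry (oxygen on C7 and C8a around prenyl on C8) follows from the polarity of the ynol ether and is locked by the tether, which also excludes the hetero-[4+2] mode of the acylketene because that would place a double bond at a bridgehead. The selectivity needed is cycloaddition ahead of retro-ene or [3,3] loss of the benzylic ynol ether; generating 23 photochemically near 5 °C at high dilution, and heating only after the ynol ether has been consumed in 24, should secure it.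

Step 14
Reactants: 26 (2S)-2-Ar-7-hydroxy-5-(methoxymethoxy)-8-(3-methylbut-2-en-1-yl)chroman-4-one
Product: 27 (2S)-5,7-dihydroxy-2-[4-hydroxy-3-methoxy-2-(3-methylbut-2-en-1-yl)phenyl]-8-(3-methylbut-2-en-1-yl)chroman-4-one (CNP0282226.1)
Conditions: HCl (3 M aq.), MeOH, 40 °C
Reagents that add atoms: none
Why: Acid-catalysed acetal exchange with methanol removes both MOM ethers, the peri 5-ether fastest through assistance by the C4 carbonyl; the conditions are of the kind used for prenylated flavanones, and the mild temperature limits chroman formation at the 8-prenyl/7-hydroxyl pair and leaves C2 untouched.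

## Compound list

1 | vanillin (4-hydroxy-3-methoxybenzaldehyde) | COc1cc(C=O)ccc1O | starting material
2 | 3-methoxy-4-(methoxymethoxy)benzaldehyde | COCOc1ccc(C=O)cc1OC | intermediate
3 | prenyl bromide (1-bromo-3-methylbut-2-ene) | CC(C)=CCBr | starting material
4 | lithium α-amino alkoxide from 2 and lithium [2-(dimethylamino)ethyl](methyl)amide | COCOc1ccc(C(O[Li])N(C)CCN(C)C)cc1OC | intermediate
5 | C2-lithiated amino alkoxide | COCOc1ccc(C(O[Li])N(C)CCN(C)C)c([Li])c1OC | intermediate
6 | 3-methoxy-4-(methoxymethoxy)-2-(3-methylbut-2-en-1-yl)benzaldehyde | COCOc1ccc(C=O)c(CC=C(C)C)c1OC | intermediate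
7 | (S)-2-hydroxy-1,2,2-triphenylethyl acetate ((S)-HYTRA) | CC(=O)O[C@@H](c1ccccc1)C(O)(c1ccccc1)c1ccccc1 | starting material
8 | dilithium enolate of 7 | C=C(O[Li])O[C@@H](c1ccccc1)C(O[Li])(c1ccccc1)c1ccccc1 | intermediate
9 | (S)-2-hydroxy-1,2,2-triphenylethyl (3S)-3-hydroxy-3-Ar-propanoate | O=C(C[C@H](O)c1ccc(OCOC)c(OC)c1CC=C(C)C)O[C@@H](c1ccccc1)C(O)(c1ccccc1)c1ccccc1 | intermediate
10 | (1S)-1-Ar-propane-1,3-diol | OCC[C@H](O)c1ccc(OCOC)c(OC)c1CC=C(C)C | intermediate
11 | (1S)-1-Ar-3-[(triisopropylsilyl)oxy]propan-1-ol | CC(C)[Si](OCC[C@H](O)c1ccc(OCOC)c(OC)c1CC=C(C)C)(C(C)C)C(C)C | intermediate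
12 | trichloroethylene | ClC=C(Cl)Cl | starting material
13 | (E)-1,2-dichlorovinyl ether of 11 | CC(C)[Si](OCC[C@H](O/C(Cl)=C\Cl)c1ccc(OCOC)c(OC)c1CC=C(C)C)(C(C)C)C(C)C | intermediate
14 | lithium alkynyl ether (lithium acetylide of the ethynyl ether of 11) | CC(C)[Si](OCC[C@H](OC#C[Li])c1ccc(OCOC)c(OC)c1CC=C(C)C)(C(C)C)C(C)C | intermediate
15 | triisopropyl{(3S)-3-Ar-3-[(5-methylhex-4-en-1-yn-1-yl)oxy]propoxy}silane | CC(C)[Si](OCC[C@H](OC#CCC=C(C)C)c1ccc(OCOC)c(OC)c1CC=C(C)C)(C(C)C)C(C)C | intermediate
16 | (3S)-3-Ar-3-[(5-methylhex-4-en-1-yn-1-yl)oxy]propan-1-ol | OCC[C@H](OC#CCC=C(C)C)c1ccc(OCOC)c(OC)c1CC=C(C)C | intermediate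
17 | (3S)-3-Ar-3-[(5-methylhex-4-en-1-yn-1-yl)oxy]propanal | O=CC[C@H](OC#CCC=C(C)C)c1ccc(OCOC)c(OC)c1CC=C(C)C | intermediate
18 | cyclobutane-1,3-dione | O=C1CC(=O)C1 | starting material
19 | 3-(methoxymethoxy)cyclobut-2-en-1-one | COCOC1=CC(=O)C1 | intermediate
20 | 2-iodo-3-(methoxymethoxy)cyclobut-2-en-1-one | COCOC1=C(I)C(=O)C1 | intermediate
21 | 2-{(3S)-3-Ar-1-hydroxy-3-[(5-methylhex-4-en-1-yn-1-yl)oxy]propyl}-3-(methoxymethoxy)cyclobut-2-en-1-one (both carbinol epimers) | COCOC1=C(C(O)C[C@H](OC#CCC=C(C)C)c2ccc(OCOC)c(OC)c2CC=C(C)C)C(=O)C1 | intermediate
22 | 2-{(3S)-3-Ar-3-[(5-methylhex-4-en-1-yn-1-yl)oxy]propanoyl}-3-(methoxymethoxy)cyclobut-2-en-1-one | COCOC1=C(C(=O)C[C@H](OC#CCC=C(C)C)c2ccc(OCOC)c(OC)c2CC=C(C)C)C(=O)C1 | intermediate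
23 | acyl vinylketene from ring opening of 22 | C=C(OCOC)C(=C=O)C(=O)C[C@H](OC#CCC=C(C)C)c1ccc(OCOC)c(OC)c1CC=C(C)C | intermediate
24 | fused vinylcyclobutenone (ring C closed; quaternary C4a bearing the 1-(methoxymethoxy)vinyl group) | C=C(OCOC)C12C(=O)C[C@@H](c3ccc(OCOC)c(OC)c3CC=C(C)C)OC1=C(CC=C(C)C)C2=O | intermediate
25 | dienylketene from ring opening of 24 | C=C(OCOC)C1=C(C(CC=C(C)C)=C=O)O[C@H](c2ccc(OCOC)c(OC)c2CC=C(C)C)CC1=O | intermediate
26 | (2S)-2-Ar-7-hydroxy-5-(methoxymethoxy)-8-(3-methylbut-2-en-1-yl)chroman-4-one | COc1c(OCOC)ccc([C@@H]2CC(=O)c3c(OCOC)cc(O)c(CC=C(C)C)c3O2)c1CC=C(C)C | intermediate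
27 | (2S)-5,7-dihydroxy-2-[4-hydroxy-3-methoxy-2-(3-methylbut-2-en-1-yl)phenyl]-8-(3-methylbut-2-en-1-yl)chroman-4-one | COc1c(O)ccc([C@@H]2CC(=O)c3c(O)cc(O)c(CC=C(C)C)c3O2)c1CC=C(C)C | target

## Step count and least certain steps

Total: 14 steps. Longest linear sequence: 12 steps (steps 1–8 and 11–14 from 1); steps 9 and 10 form a two-step branch.

Step 13 (key step, carrying the label for a new method). The most likely failures are:
- fragmentation of the secondary benzylic ynol ether (retro-ene through the C3 hydrogens, or a [3,3] shift onto the free ortho position of ring B) before the ketene is captured;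
- unproductive photochemistry of the acylated vinylogous ester;
- stalling of the cascade at the fused cyclobutenone stage;
- intermolecular acylation of the product phenol by unreacted ketene.

All follow from the fact that neither the intramolecular mode nor an acyl-substituted vinylketene has precedent in this benzannulation. The fallback uses known chemistry only, sets out from 6 and returns at 27:
- 6 is condensed under Claisen–Schmidt conditions (KOH, EtOH) with 1-[2,6-dihydroxy-4-(methoxymethoxy)phenyl]ethan-1-one F1, which is one MOM protection away from commercial 2',4',6'-trihydroxyacetophenone. This gives (E)-1-[2,6-dihydroxy-4-(methoxymethoxy)phenyl]-3-Ar-prop-2-en-1-one F2.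
- NaOAc in refluxing EtOH closes F2 to racemic 2-Ar-5-hydroxy-7-(methoxymethoxy)chroman-4-one F3. Ring A is symmetric at this stage, so no 6/8 ambiguity arises.
- Mitsunobu O-prenylation of the 5-hydroxyl gives racemic 2-Ar-7-(methoxymethoxy)-5-[(3-methylbut-2-en-1-yl)oxy]chroman-4-one F4.
- Eu(fod)3 in warm CHCl3 effects the Claisen–Cope relocation to C8, giving racemic 2-Ar-5-hydroxy-7-(methoxymethoxy)-8-(3-methylbut-2-en-1-yl)chroman-4-one F5.
- Separation on a chiral stationary phase gives (2S)-2-Ar-5-hydroxy-7-(methoxymethoxy)-8-(3-methylbut-2-en-1-yl)chroman-4-one F6, which the conditions of step 14 convert into 27.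

Step 11. The concerns are slow oxidative addition at the electron-rich α-iodo vinylogous ester, cleavage of the vinylogous MOM ether or hydration of the ynol ether by Lewis-acidic chromium salts during a long reaction, and β-elimination of the alkynyloxy group from the aldehyde. The fallback sets out from 20 and 17 and returns at 21. It replaces the nickel/chromium redox coupling by a polar organomagnesium addition: iodine–magnesium exchange of 20 with iPrMgCl·LiCl in THF at −78 °C gives [2-(methoxymethoxy)-4-oxocyclobut-1-en-1-yl]magnesium chloride F7, to which 17 is added at the same temperature.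

Step 6. The concerns are attack at the tertiary end of 3 (SN2′), base-induced isomerisation of the skipped enyne to an allene under excess acetylide, incomplete alkylation, and sigmatropic loss of the benzylic alkynyl ether on warming. The fallback sets out from 11 and returns at 15. It separates ynol ether formation from C–C bond formation: 13 and 14 are generated as before, but 14 is quenched with methanol to the terminal alkynyl ether triisopropyl{(3S)-3-Ar-3-(ethynyloxy)propoxy}silane F8. F8 is then coupled with 3 under near-neutral copper catalysis (CuI, K2CO3, NaI, DMF, rt).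

Step 2. The concern is competing or double metalation ortho to the 4-MOM ether at C5, since this group is a director in its own right, which would erode regioselectivity. The fallback sets out from 1 and returns at 6. It removes the competing director:
- 1 is silylated (TIPSCl, imidazole) to 3-methoxy-4-[(triisopropylsilyl)oxy]benzaldehyde F9.
- The same amino alkoxide metalation and prenylation, now with only the cooperative C2 site activated, gives 3-methoxy-2-(3-methylbut-2-en-1-yl)-4-[(triisopropylsilyl)oxy]benzaldehyde F10.
- Bu4NF releases 4-hydroxy-3-methoxy-2-(3-methylbut-2-en-1-yl)benzaldehyde F11, and MOMCl with iPr2NEt converts it into 6.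

## Further compounds

F1 | step 13 | 1-[2,6-dihydroxy-4-(methoxymethoxy)phenyl]ethan-1-one | CC(=O)c1c(O)cc(OCOC)cc1O
F2 | step 13 | (E)-1-[2,6-dihydroxy-4-(methoxymethoxy)phenyl]-3-Ar-prop-2-en-1-one | COCOc1cc(O)c(C(=O)/C=C/c2ccc(OCOC)c(OC)c2CC=C(C)C)c(O)c1
F3 | step 13 | racemic 2-Ar-5-hydroxy-7-(methoxymethoxy)chroman-4-one | COc1c(OCOC)ccc(C2CC(=O)c3c(O)cc(OCOC)cc3O2)c1CC=C(C)C
F4 | step 13 | racemic 2-Ar-7-(methoxymethoxy)-5-[(3-methylbut-2-en-1-yl)oxy]chroman-4-one | COc1c(OCOC)ccc(C2CC(=O)c3c(OCC=C(C)C)cc(OCOC)cc3O2)c1CC=C(C)C
F5 | step 13 | racemic 2-Ar-5-hydroxy-7-(methoxymethoxy)-8-(3-methylbut-2-en-1-yl)chroman-4-one | COc1c(OCOC)ccc(C2CC(=O)c3c(O)cc(OCOC)c(CC=C(C)C)c3O2)c1CC=C(C)C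
F6 | step 13 | (2S)-2-Ar-5-hydroxy-7-(methoxymethoxy)-8-(3-methylbut-2-en-1-yl)chroman-4-one | COc1c(OCOC)ccc([C@@H]2CC(=O)c3c(O)cc(OCOC)c(CC=C(C)C)c3O2)c1CC=C(C)C
F7 | step 11 | [2-(methoxymethoxy)-4-oxocyclobut-1-en-1-yl]magnesium chloride | COCOC1=C([Mg]Cl)C(=O)C1
F8 | step 6 | triisopropyl{(3S)-3-Ar-3-(ethynyloxy)propoxy}silane | CC(C)[Si](OCC[C@H](OC#C)c1ccc(OCOC)c(OC)c1CC=C(C)C)(C(C)C)C(C)C
F9 | step 2 | 3-methoxy-4-[(triisopropylsilyl)oxy]benzaldehyde | COc1cc(C=O)ccc1O[Si](C(C)C)(C(C)C)C(C)C
F10 | step 2 | 3-methoxy-2-(3-methylbut-2-en-1-yl)-4-[(triisopropylsilyl)oxy]benzaldehyde | COc1c(O[Si](C(C)C)(C(C)C)C(C)C)ccc(C=O)c1CC=C(C)C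
F11 | step 2 | 4-hydroxy-3-methoxy-2-(3-methylbut-2-en-1-yl)benzaldehyde | COc1c(O)ccc(C=O)c1CC=C(C)C
A1 | alternative 1 | 2-iodo-3,5-bis(methoxymethoxy)-6-(3-methylbut-2-en-1-yl)phenol | Oc1c(I)c(OCOC)cc(OCOC)c1CC=C(C)C
A2 | alternative 1 | carbon monoxide | [C-]#[O+]
A3 | alternative 1 | 1-ethynyl-3-methoxy-4-(methoxymethoxy)-2-(3-methylbut-2-en-1-yl)benzene | C#Cc1ccc(OCOC)c(OC)c1CC=C(C)C
A4 | alternative 1 | 2-Ar-5,7-bis(methoxymethoxy)-8-(3-methylbut-2-en-1-yl)-4H-chromen-4-one | COc1c(OCOC)ccc(-c2cc(=O)c3c(OCOC)cc(OCOC)c(CC=C(C)C)c3o2)c1CC=C(C)C
A5 | alternative 2 | (2S)-7-(methoxymethoxy)-2-[4-(methoxymethoxy)-3-[(2-methylbut-3-en-2-yl)oxy]phenyl]-5-[(3-methylbut-2-en-1-yl)oxy]chroman-4-one | COCOc1ccc([C@@H]2CC(=O)c3c(OCC=C(C)C)cc(OCOC)cc3O2)cc1OC(C)(C)C=C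
A6 | alternative 2 | (2S)-5-hydroxy-2-[3-hydroxy-4-(methoxymethoxy)-2-(3-methylbut-2-en-1-yl)phenyl]-7-(methoxymethoxy)-8-(3-methylbut-2-en-1-yl)chroman-4-one | COCOc1ccc([C@@H]2CC(=O)c3c(O)cc(OCOC)c(CC=C(C)C)c3O2)c(CC=C(C)C)c1O
A7 | alternative 3 | (1S)-1-Ar-3-[2-bromo-4,6-bis(methoxymethoxy)-3-(3-methylbut-2-en-1-yl)phenyl]propane-1,3-diol (either C3 epimer) | COc1c(OCOC)ccc([C@@H](O)CC(O)c2c(OCOC)cc(OCOC)c(CC=C(C)C)c2Br)c1CC=C(C)C
A8 | alternative 3 | (2S)-2-Ar-5,7-bis(methoxymethoxy)-8-(3-methylbut-2-en-1-yl)chroman-4-ol (either C4 epimer) | COc1c(OCOC)ccc([C@@H]2CC(O)c3c(OCOC)cc(OCOC)c(CC=C(C)C)c3O2)c1CC=C(C)C
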